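At the time of reading, 1.5 h, you want to know what stands in a stirred flask where a solid substrate dissolves and meets partner added in portions.

| setting | amber | ochre | flask |
|---|---|---|---|
| solid substrate | 0.050 M | 0.075 M | 0.10 M |
| partner | 1.05 equiv (in portions, 4) | 1.05 equiv (in portions, 4) | 1.05 equiv (in portions, 4) |
| remark | run made earlier; portions every 25 s | run made earlier; portions every 25 s | the portions of partner follow each other after 25 s, the first at the start |
| time |  |  | 1.5 h |

| run | time / min | solid substrate / % | target / % | starting material / % |
|---|---|---|---|---|
| amber | 8.00 | 39.5 | 48.7 | 4.4 |
| amber | 15.0 | 27.3 | 51.4 | 7.1 |
| amber | 25.0 | 26.0 | 51.3 | 8.9 |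
| amber | 40.0 | 25.6 | 52.3 | 8.4 |
| amber | 60.0 | 25.3 | 51.7 | 9.0 |
| amber | 120 | 25.2 | 52.3 | 7.5 |
| ochre | 20.0 | 40.5 | 44.0 | 5.5 |
| ochre | 40.0 | 40.0 | 44.1 | 5.4 |
| ochre | 50.0 | 39.5 | 43.7 | 5.7 |
| ochre | 80.0 | 40.6 | 44.4 | 5.3 |
| ochre | 90.0 | 40.0 | 44.4 | 5.7 |
| ochre | 120 | 40.5 | 43.9 | 6.4 |

(scatter of a reading: 0.5 percentage points)

- given per volume of solution although it is solid: solid substrate
- at the start none of the solid substrate is in solution
- what has only dissolved of solid substrate counts as not reacted
- what has gone from starting material into another species counts as reacted, even if it can come back
- starting material means what is dissolved; the solid is not counted in it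
- the reaction counts as stopped when no species that holds the solid substrate changes by six tenths of a point or more over the second half of the time

* which holds at 1.5 h: what has brought the reaction to rest, or that it has not come to rest (for what has run out or reacted, a solid counts together with what of it has only dissolved) (it is still moving / all of the solid substrate has reacted / the partner has run out first)
* part of the solid substrate that has turned into other species by 1.5 h (what has only dissolved does not count)
* how much target there is at 1.5 h, in percent of the solid substrate charged
* how much starting material there is at 1.5 h, in percent of the solid substrate charged

Both earlier runs stop moving early and keep solid. The amber solid reads 25.3% at 60.0 min and 25.2% at 120 min; the ochre solid reads 40.5% at 20.0 min and 40.5% at 120 min. What counts, then, is how the partner charge divided. Target on the plateau averages 51.9% in amber and 44.1% in ochre. Dividing by the equivalents, and taking one partner per target, gives the partner share, the fraction of the partner charge found as target: 49.4% in amber and 42.0% in ochre.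

Two first-order exits with constant rate constants give a share independent of the charge, but ochre's share is lower than amber's. So go to logarithms. Let x be the partner charge as a multiple of amber's. Ochre has log10 x = 0.176, and log10 of the share moved by −0.0705. Their ratio, −0.403, is the share exponent, the slope of log share against log partner charge, read from these two runs. The flask has x = 2.00, so its share is amber's times 0.756, which is 37.4%. Multiplied by 1.05 equiv, my reckoning gives target 39.3%.

The forecast says the partner has run out first, with conversion 45.3%, target 38% and starting material 4.2%. Its ground: "Both runs stop with solid left, so the partner is lost." Its target is lower than mine.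

The flask gives the partner has run out first, with partner 0%, conversion 46.6%, target 39.2% and starting material 4.10%.

    starting material ⇌ reactive form (K = 0.00550, k = 0.420 /s)
    partner + reactive form → target (k = 710 /M/s)
    starting material ⇌ dormant form (K = 1.80, k = 0.0170 /s)
    solid substrate ⇌ starting material, rate k4*(cs4 - [starting material]) while solid is left; crystals form when [starting material] > cs4 (solubility = 4.10 mM, k = 0.0220 /s)
    partner → decomposed reagent (k = 0.00320 /s)

Although charged at 1.05 equiv, the partner in this flask stands at 0% with solid substrate 49.3% still lying there, and at 15.0 h the target stands at 39.2%, so waiting adds nothing. A neighbouring flask keeps the solid charge and takes partner at 0.420 equiv. Its x is 0.800, so the exponent, −0.403, lifts the share to 54.1% and gives target 22.7%. Simulated, that neighbour ends with partner 0%, solid or dissolved substrate 70%, and target 22.2%.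

Readings and results come from a simulation on assumed constants, noise included.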